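## Structural features

The target is a 2,3-dimethylchroman-4-one: pyranone ring B (O1, C2, C3, C4, C4a, C8a) is fused to benzene ring A (C4a to C8a). Ring A is hexasubstituted and is in substance a phloroglucinol whose three oxygens (O1 in ring B, free 5-OH, free 7-OH) and three carbons (C4a acyl, C6 prenyl, C8 alkyl) are all different. C8 carries a methyl hexanoate chain (C1' ester carbon to C6') joined through C3', so C3' is a benzylic stereocentre (S) flanked by the two ortho oxygens O1 and O7. C2 (S) and C3 (S) are adjacent and trans; C3 is alpha to the C4 ketone and epimerisable, trans being the thermodynamic arrangement, whereas C3' is isolated from C2 by ring A and a freely rotating bond and cannot be relayed from it. Fragile groups are the prenyl alkene (hydrogenation, acid-induced cyclisation onto 5-OH or 7-OH), the beta-aryloxy ketone of ring B (retro-oxa-Michael opening and C3 epimerisation in base), the methyl ester (lactonisation onto 7-OH to a dihydrocoumarin) and the electron-rich ring itself. The real difficulty is twofold: the isolated C3' stereocentre on the most hindered carbon of ring A, and the regiochemistry of ring A, where ring B must close on the oxygen next to C8 and not on the one next to C6. The key step exploits the ortho relationship O1–C8a–C8–C3': C3' can be delivered to C8 from the oxygen that becomes O1 by a [3,3] shift that carries its configuration from a C–O stereocentre, and because a 3,5-disubstituted phenyl ether has two equivalent ortho carbons, the same event leaves that oxygen as the only free hydroxyl of ring A.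

## Logic of the disconnections

**22 to 20 + 21.** The C6–C1'' bond (ring A to prenyl) is cut first. C6 is the last unsubstituted carbon of ring A in 20, so no regiochemical choice exists, and the prenyl alkene is the one group that could not survive the hydrogenation placed before it. The forward step must favour C- over O-alkylation and use a base that spares the ester and C3.

**20 to 19.** Two O–benzyl bonds (O5, O7) are restored and the C4'–C5' single bond is traced back to an E alkene. One hydrogenation then removes both protecting groups and saturates the chain. The demand is that the C4 ketone and the C2–O1 bond are left alone.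

**19 to 16.** The C4–C4a bond (aryl ketone) is cut. In 16 the acyl group hangs from the ether oxygen and only one ring carbon ortho to that oxygen is unsubstituted, so the six-membered closure has no alternative. The forward acylation must be mild enough for the benzyl ethers, the alkene and C2, and it must return the side-chain carboxyl as its methyl ester.

**16 to 15 to 9 + 14.** After adjusting the ester level, the O1–C2 bond is cut. In 9 the future O1 is the only free hydroxyl, so the three ring oxygens need not be told apart by reagent selectivity. C2 then arises by SN2 inversion of a carbinol and C3 is carried in from 14. The demand is that substitution outruns elimination at a hindered, ester-activated secondary alcohol.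

**14 to 13 to 10 + 11.** The bond between the two future ring-B stereocentres is cut in an auxiliary-controlled syn-aldol sense. Both centres are then set together with a predictable sense from commercial materials.

**9 to 6 (key).** The C8–C3' bond is cut and the oxygen that becomes O1 is reconnected to C5', which is a retro-[3,3] shift. The benzylic stereocentre is traced back to a C–O stereocentre, the most hindered C–C bond of the target to an ether bond, and ring A to a twofold-symmetric ether. The demands on the forward step are a pure E alkene and configurationally pure C5' in 6, a strong preference for the methyl-equatorial transition state, and suppression of follow-up reactions of the ortho-allylphenol.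

**6 to 4 + 5; 4 to 3; 3 to 1 + 2.** The C2'–C3' bond is cut (alkenylboron plus alpha-bromo ester), then the C–B bond (hydroboration of a terminal alkyne), then the O–C5' bond (inversion of a commercial propargylic alcohol by a symmetric phenol). The E geometry comes from syn hydrometalation and the C5' configuration from the chiral pool. The coupling must not conjugate the beta,gamma-unsaturated ester or ionise the allylic aryl ether.

## Other disconnections considered

**Alternative 1:** The first thought is to read the side chain as a reduced, ring-opened 4-propylcoumarin: cut C2'–H/C3'–H and the ester O–CH3 and reconnect C1' to O7. Pechmann condensation of phloroglucinol with ethyl 3-oxohexanoate would give A1. Tigloylation with oxa-Michael closure, then prenylation, would have to deliver pyranocoumarin A2. The forward key step would be an enantioselective conjugate reduction of the coumarin C=C bond of A2 (CuH from Cu(OAc)2, a chiral bisphosphine and a silane) to dihydrocoumarin A3, followed by methanolysis. The chosen plan is preferred on three grounds: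
- A2 needs acylation of A1 at the carbon between its two hydroxyls and closure onto the hydroxyl peri to the propyl group. Nothing in A1 disfavours acylation at the other free carbon or closure on the other hydroxyl, so two regiochemical choices are left open.
- The hydride would have to reach a fully substituted beta-carbon shielded by a peri ether oxygen, in the presence of an aryl ketone and a prenyl alkene.
- The Claisen plan removes both regiochemical choices by symmetry and sets C3' intramolecularly.

**Alternative 2:** Cut C8–C3' with the arene as nucleophile: a Hayashi–Miyaura conjugate addition of arylboronate A4 to methyl (E)-hex-2-enoate, catalysed by [RhCl(C2H4)2]2 with a chiral diene. The chosen plan is preferred on three grounds: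
- A4 presupposes a C8-selective borylation on a ring whose C6 prenylation is itself unsolved.
- The boron sits between two ortho oxygens, which favours protodeboronation under aqueous base and slows transmetalation for steric reasons. The most hindered bond of the target would be made intermolecularly, whereas the [3,3] shift makes it within one molecule.
- Two acetal groups would afterwards have to be removed with acid next to a prenyl group.

**Alternative 3:** Use a temporary lactone: cut C8–C3' and C1'–OMe and reconnect C1' to O7. An N-heterocyclic-carbene-catalysed oxidative [3+3] annulation of phenol A5 with hex-2-ynal (alpha,beta-unsaturated acyl azolium; conjugate addition by C8, lactonisation on O7) would give A3, and methanolysis would give the target. The ring absent from the target would tie O7 to the carboxyl in one operation, but the chosen plan is preferred on three grounds: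
- A5 needs the prenyl group unambiguously at C6, so the regiochemical problem of ring A is moved, not solved.
- The nucleophilic carbon belongs to an acylphloroglucinol whose ketone lowers its reactivity well below that of the naphthols and simple electron-rich phenols for which this annulation type is established.
- Enantiocontrol would rest on catalyst discrimination for a beta-propyl acyl azolium, where the facial bias is smaller than for beta-aryl cases, whereas in the chosen plan the sense follows from the mechanism of a suprafacial shift.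

Key step: step 4

Assumption: the trans C2/C3 arrangement is taken as the thermodynamically preferred one, so that C3, once set, is not endangered by the mild acid and base used later; both enantiomers of but-3-yn-2-ol and the propionyl oxazolidinone 10 are taken as commercial.

## Steps

Step 1
Reactants: 1 3,5-bis(benzyloxy)phenol; 2 (R)-but-3-yn-2-ol
Product: 3 (S)-1,3-bis(benzyloxy)-5-(but-3-yn-2-yloxy)benzene
Conditions: PPh3, DIAD, THF, 0 °C to rt
Reagents that add atoms: none
Why: Mitsunobu etherification: the phenoxide displaces the alkoxyphosphonium of the secondary propargylic alcohol by SN2 with inversion, turning the R carbinol into the S ether carbon (the future C5'); a propargylic centre has no productive SN2' outlet, and the symmetric phenol offers only one kind of oxygen.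

Step 2
Reactants: 3 (S)-1,3-bis(benzyloxy)-5-(but-3-yn-2-yloxy)benzene
Product: 4 2-[(1E,3S)-3-[3,5-bis(benzyloxy)phenoxy]but-1-en-1-yl]-4,4,5,5-tetramethyl-1,3,2-dioxaborolane
Conditions: HBpin (1.3 equiv), Cp2Zr(H)Cl (5 mol%), Et3N (10 mol%), neat, 60 °C
Reagents that add atoms: pinacolborane, CC1(C)OBOC1(C)C
Why: Zirconium-hydride-catalysed hydroboration of a terminal alkyne: syn addition with boron at the terminal carbon should give only the E alkenylboronate; the ether stereocentre is not involved.

Step 3
Reactants: 4 2-[(1E,3S)-3-[3,5-bis(benzyloxy)phenoxy]but-1-en-1-yl]-4,4,5,5-tetramethyl-1,3,2-dioxaborolane; 5 methyl bromoacetate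
Product: 6 methyl (3E,5S)-5-[3,5-bis(benzyloxy)phenoxy]hex-3-enoate
Conditions: Pd(OAc)2 (3 mol%), P(o-tol)3 (9 mol%), K3PO4, THF/H2O, rt
Reagents that add atoms: none
Why: Suzuki–Miyaura coupling of an alkenylboronate with an alpha-bromo ester (sp2–sp3): transmetalation and reductive elimination retain the E geometry and install the CH2CO2Me arm; room temperature and a mild base are chosen so that the beta,gamma-unsaturated ester is not conjugated and zerovalent palladium does not ionise the allylic aryl ether.

Step 4
Reactants: 6 methyl (3E,5S)-5-[3,5-bis(benzyloxy)phenoxy]hex-3-enoate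
Product: 9 methyl (3R,4E)-3-[2,4-bis(benzyloxy)-6-hydroxyphenyl]hex-4-enoate, via ortho-dienone 7 (not isolated), via trimethylsilyl ether 8 (not isolated)
Conditions: N,O-bis(trimethylsilyl)acetamide (2 equiv), 1,2-dichlorobenzene (0.05 M), 165 °C, Ar; then K2CO3, MeOH, 0 °C
Reagents that add atoms: none
Why: Thermal aromatic Claisen rearrangement, a concerted suprafacial [3,3] sigmatropic shift in which the O–C5' bond breaks while C3' bonds to an ortho carbon of the ring, giving dienone 7, which re-aromatises and is silylated in situ to 8. The closest known reaction type is the rearrangement of enantiopure alpha-methyl-gamma-substituted allyl aryl ethers, which transfers chirality from the C–O carbon to the new benzylic carbon. No ring of the target is closed; the only cyclic array is the six-membered pericyclic transition state. The new stereocentre C3' is controlled by the S configuration at C5' together with the E geometry of C3'=C4' in 6: with the C6' methyl pseudo-equatorial the oxygen leaves from, and the arene adds to, the same face of the allyl unit, which gives R at C3' and an E C4'=C5' alkene, and since the arene carries no stereochemical element, chair and boat arrangements give the same result. The selectivities needed are ortho against ortho', which is moot because the two ortho carbons of the 3,5-bis(benzyloxy)phenyl ring are equivalent, and ortho against para, which is secured by the ortho hydrogens that let 7 enolise before a Cope relay. The one leak is the transition state with the methyl pseudo-axial (Z alkene, opposite configuration at C3'), disfavoured by the 1,3-interaction of an axial methyl; any Z isomer would be removed on AgNO3-impregnated silica before step 10. N,O-Bis(trimethylsilyl)acetamide takes the free ortho-allylphenol out of play and so blocks the abnormal Claisen pathway (homodienyl hydrogen shift to a spirocyclopropane dienone, which here would reopen toward the conjugated ester) and lactonisation onto the methyl ester, and K2CO3 in MeOH then releases 9. The shift thereby makes the most hindered C–C bond of the target, sets its isolated stereocentre and marks the oxygen that becomes O1 as the only free hydroxyl of ring A.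

Step 5
Reactants: 10 (4S)-4-benzyl-3-propanoyl-1,3-oxazolidin-2-one; 11 acetaldehyde
Product: 13 (4S)-4-benzyl-3-[(2S,3R)-3-hydroxy-2-methylbutanoyl]-1,3-oxazolidin-2-one, via dibutylboron Z-enolate 12 (not isolated)
Conditions: Bu2BOTf, iPr2NEt, CH2Cl2, 0 °C; then MeCHO, −78 to 0 °C; then pH 7 buffer, MeOH, 30% H2O2, 0 °C
Reagents that add atoms: none
Why: Evans syn-aldol reaction: the Z boron enolate 12 adds to acetaldehyde through a closed chair transition state on the face away from the benzyl group, which sets the alpha carbon as S and the carbinol carbon as R (the future C3 and, after inversion, C2 of ring B).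

Step 6
Reactants: 13 (4S)-4-benzyl-3-[(2S,3R)-3-hydroxy-2-methylbutanoyl]-1,3-oxazolidin-2-one
Product: 14 methyl (2S,3R)-3-hydroxy-2-methylbutanoate
Conditions: NaOMe (1.1 equiv), MeOH, 0 °C, 10 min; NH4Cl quench
Reagents that add atoms: sodium methoxide, C[O-].[Na+]
Why: Methanolysis of the N-acyl oxazolidinone at the exocyclic carbonyl releases the methyl ester and the auxiliary; short contact at 0 °C should avoid retro-aldol cleavage and alpha-epimerisation, so both stereocentres are carried over.

Step 7
Reactants: 9 methyl (3R,4E)-3-[2,4-bis(benzyloxy)-6-hydroxyphenyl]hex-4-enoate; 14 methyl (2S,3R)-3-hydroxy-2-methylbutanoate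
Product: 15 methyl (3R,4E)-3-[2,4-bis(benzyloxy)-6-{[(2S,3S)-4-methoxy-3-methyl-4-oxobutan-2-yl]oxy}phenyl]hex-4-enoate
Conditions: PPh3, DIAD, toluene, 0 °C to rt
Reagents that add atoms: none
Why: Mitsunobu etherification of the only free phenol of 9: SN2 inversion converts the 3R carbinol of 14 into the S-configured O–CH carbon (future C2) while the alpha-methyl centre (future C3) is untouched, giving the anti ether that corresponds to the trans ring; the other two ring oxygens are benzylated, so the future O1 is addressed without a regiochemical choice.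

Step 8
Reactants: 15 methyl (3R,4E)-3-[2,4-bis(benzyloxy)-6-{[(2S,3S)-4-methoxy-3-methyl-4-oxobutan-2-yl]oxy}phenyl]hex-4-enoate
Product: 16 (3R,4E)-3-[2,4-bis(benzyloxy)-6-{[(2S,3S)-3-carboxybutan-2-yl]oxy}phenyl]hex-4-enoic acid
Conditions: LiOH·H2O (6 equiv), THF/MeOH/H2O, rt; then 1 M HCl to pH 3, 0 °C
Reagents that add atoms: lithium hydroxide, [Li+].[OH-]
Why: Saponification of both methyl esters by acyl–oxygen cleavage; hydrolysis is faster than enolisation, and once the carboxylate has formed the beta-aryloxy unit is protected against E1cB loss of the phenoxide, so C2, C3 and C3' should be retained.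

Step 9
Reactants: 16 (3R,4E)-3-[2,4-bis(benzyloxy)-6-{[(2S,3S)-3-carboxybutan-2-yl]oxy}phenyl]hex-4-enoic acid
Product: 19 methyl (3R,4E)-3-[(2S,3S)-5,7-bis(benzyloxy)-2,3-dimethyl-4-oxo-3,4-dihydro-2H-chromen-8-yl]hex-4-enoate, via bis(trifluoroacetyl) mixed anhydride 17 (not isolated), via chromanone mixed anhydride 18 (not isolated)
Conditions: (CF3CO)2O (4 equiv), CH2Cl2, 0 °C; then MeOH, 0 °C to rt
Reagents that add atoms: methanol, CO
Why: Intramolecular Friedel–Crafts acylation through mixed trifluoroacetic anhydrides: only the beta-aryloxy acyl group can reach an unsubstituted ring carbon (the one ortho to the ether oxygen, which becomes C4a), so ring B closes as the six-membered ketone without touching C2 or C3. The side-chain anhydride has no ring carbon within reach and, under the acidic conditions, should transfer its non-fluorinated acyl group to methanol, which restores the methyl ester in the same flask.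

Step 10
Reactants: 19 methyl (3R,4E)-3-[(2S,3S)-5,7-bis(benzyloxy)-2,3-dimethyl-4-oxo-3,4-dihydro-2H-chromen-8-yl]hex-4-enoate
Product: 20 methyl (3S)-3-[(2S,3S)-5,7-dihydroxy-2,3-dimethyl-4-oxo-3,4-dihydro-2H-chromen-8-yl]hexanoate
Conditions: H2 (1 atm), 10% Pd/C, EtOAc/MeOH, rt
Reagents that add atoms: none
Why: One heterogeneous hydrogenation cleaves both benzyl ethers and saturates the C4'=C5' alkene to the propyl group; C3' is not touched (its descriptor changes from R to S only because the CIP ranking of its substituents changes), and the chelated, vinylogous-ester-like C4 ketone should not be reduced under these mild conditions.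

Step 11
Reactants: 20 methyl (3S)-3-[(2S,3S)-5,7-dihydroxy-2,3-dimethyl-4-oxo-3,4-dihydro-2H-chromen-8-yl]hexanoate; 21 1-bromo-3-methylbut-2-ene
Product: 22 methyl (3S)-3-[(2S,3S)-5,7-dihydroxy-2,3-dimethyl-6-(3-methylbut-2-en-1-yl)-4-oxo-3,4-dihydro-2H-chromen-8-yl]hexanoate
Conditions: NaOMe (1.1 equiv), MeOH, 0 °C; then 21 (1.2 equiv), 0 °C to rt; AcOH quench
Reagents that add atoms: none
Why: C-prenylation of an acylphloroglucinol-type phenoxide: C6 is the only unsubstituted carbon of ring A and lies ortho to both O5 and O7, and methanol as a hydrogen-bonding solvent favours C- over O-alkylation. Methoxide in methanol is degenerate toward the methyl ester and keeps the hydroxy ester from lactonising; no stereocentre is formed.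

## Compound list

1 | 3,5-bis(benzyloxy)phenol | Oc1cc(OCc2ccccc2)cc(OCc2ccccc2)c1 | starting material
2 | (R)-but-3-yn-2-ol | C[C@@H](O)C#C | starting material
3 | (S)-1,3-bis(benzyloxy)-5-(but-3-yn-2-yloxy)benzene | C[C@H](Oc1cc(OCc2ccccc2)cc(OCc2ccccc2)c1)C#C | intermediate
4 | 2-[(1E,3S)-3-[3,5-bis(benzyloxy)phenoxy]but-1-en-1-yl]-4,4,5,5-tetramethyl-1,3,2-dioxaborolane | C[C@H](Oc1cc(OCc2ccccc2)cc(OCc2ccccc2)c1)/C=C/B1OC(C)(C)C(C)(C)O1 | intermediate
5 | methyl bromoacetate | COC(=O)CBr | starting material
6 | methyl (3E,5S)-5-[3,5-bis(benzyloxy)phenoxy]hex-3-enoate | C[C@H](Oc1cc(OCc2ccccc2)cc(OCc2ccccc2)c1)/C=C/CC(=O)OC | intermediate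
7 | methyl (4E)-3-[2,4-bis(benzyloxy)-6-oxocyclohexa-2,4-dien-1-yl]hex-4-enoate (ortho-dienone; chain C3 configured as in 9, ring C1 not defined) | COC(=O)C[C@H](/C=C/C)C1C(=O)C=C(OCc2ccccc2)C=C1OCc1ccccc1 | intermediate
8 | methyl (3R,4E)-3-{2,4-bis(benzyloxy)-6-[(trimethylsilyl)oxy]phenyl}hex-4-enoate | COC(=O)C[C@H](/C=C/C)c1c(O[Si](C)(C)C)cc(OCc2ccccc2)cc1OCc1ccccc1 | intermediate
9 | methyl (3R,4E)-3-[2,4-bis(benzyloxy)-6-hydroxyphenyl]hex-4-enoate | COC(=O)C[C@H](/C=C/C)c1c(O)cc(OCc2ccccc2)cc1OCc1ccccc1 | intermediate
10 | (4S)-4-benzyl-3-propanoyl-1,3-oxazolidin-2-one | CCC(=O)N1[C@@H](Cc2ccccc2)COC1=O | starting material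
11 | acetaldehyde | CC=O | starting material
12 | (4S)-4-benzyl-3-[(1Z)-1-[(dibutylboranyl)oxy]prop-1-en-1-yl]-1,3-oxazolidin-2-one | C/C=C(\OB(CCCC)CCCC)N1[C@@H](Cc2ccccc2)COC1=O | intermediate
13 | (4S)-4-benzyl-3-[(2S,3R)-3-hydroxy-2-methylbutanoyl]-1,3-oxazolidin-2-one | O=C([C@@H](C)[C@@H](C)O)N1[C@@H](Cc2ccccc2)COC1=O | intermediate
14 | methyl (2S,3R)-3-hydroxy-2-methylbutanoate | COC(=O)[C@@H](C)[C@@H](C)O | intermediate
15 | methyl (3R,4E)-3-[2,4-bis(benzyloxy)-6-{[(2S,3S)-4-methoxy-3-methyl-4-oxobutan-2-yl]oxy}phenyl]hex-4-enoate | COC(=O)C[C@H](/C=C/C)c1c(O[C@@H](C)[C@H](C)C(=O)OC)cc(OCc2ccccc2)cc1OCc1ccccc1 | intermediate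
16 | (3R,4E)-3-[2,4-bis(benzyloxy)-6-{[(2S,3S)-3-carboxybutan-2-yl]oxy}phenyl]hex-4-enoic acid | OC(=O)C[C@H](/C=C/C)c1c(O[C@@H](C)[C@H](C)C(=O)O)cc(OCc2ccccc2)cc1OCc1ccccc1 | intermediate
17 | bis(trifluoroacetic) mixed anhydride of 16 | FC(F)(F)C(=O)OC(=O)C[C@H](/C=C/C)c1c(O[C@@H](C)[C@H](C)C(=O)OC(=O)C(F)(F)F)cc(OCc2ccccc2)cc1OCc1ccccc1 | intermediate
18 | trifluoroacetic mixed anhydride of (3R,4E)-3-[(2S,3S)-5,7-bis(benzyloxy)-2,3-dimethyl-4-oxo-3,4-dihydro-2H-chromen-8-yl]hex-4-enoic acid | FC(F)(F)C(=O)OC(=O)C[C@H](/C=C/C)c1c(OCc2ccccc2)cc(OCc2ccccc2)c2c1O[C@@H](C)[C@H](C)C2=O | intermediate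
19 | methyl (3R,4E)-3-[(2S,3S)-5,7-bis(benzyloxy)-2,3-dimethyl-4-oxo-3,4-dihydro-2H-chromen-8-yl]hex-4-enoate | COC(=O)C[C@H](/C=C/C)c1c(OCc2ccccc2)cc(OCc2ccccc2)c2c1O[C@@H](C)[C@H](C)C2=O | intermediate
20 | methyl (3S)-3-[(2S,3S)-5,7-dihydroxy-2,3-dimethyl-4-oxo-3,4-dihydro-2H-chromen-8-yl]hexanoate | CCC[C@@H](CC(=O)OC)c1c(O)cc(O)c2c1O[C@@H](C)[C@H](C)C2=O | intermediate
21 | 1-bromo-3-methylbut-2-ene | CC(C)=CCBr | starting material
22 | methyl (3S)-3-[(2S,3S)-5,7-dihydroxy-2,3-dimethyl-6-(3-methylbut-2-en-1-yl)-4-oxo-3,4-dihydro-2H-chromen-8-yl]hexanoate | CCC[C@@H](CC(=O)OC)c1c(O)c(CC=C(C)C)c(O)c2c1O[C@@H](C)[C@H](C)C2=O | target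

## Step count and least certain steps

Total: 11 steps. Longest linear sequence: 9 steps (1 to 3, 4, 6, 9, 15, 16, 19, 20, 22); the branch 10 to 13 to 14 adds 2.

**Step 4 (key step).** What may go wrong:
- Partial passage through the transition state with the C6' methyl pseudo-axial gives the Z alkene with the opposite sense at C3', which after step 10 would appear as erosion of enantiomeric purity at the benzylic centre.
- The beta,gamma-unsaturated ester of 6 may conjugate thermally before it rearranges.
- Incomplete silylation would allow abnormal Claisen isomerisation of the ortho-allylphenol.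

Fallback (sets out from 1, returns at 20): the stereocentre is set by a catalyst instead of by transfer. Phenol 1 and (E)-hex-2-enal undergo an iminium-catalysed Friedel–Crafts alkylation/hemiacetalisation (2-[diphenyl(trimethylsilyloxy)methyl]pyrrolidine of the enantiomeric series that, by the usual shielding model, leads to 4S; benzoic acid, toluene, 0 °C) to the lactol (4S)-5,7-bis(benzyloxy)-4-propylchroman-2-ol F1. Oxidation (TEMPO, PhI(OAc)2) gives the lactone (4S)-5,7-bis(benzyloxy)-4-propylchroman-2-one F2, and NaOMe in MeOH opens it to methyl (3S)-3-[2,4-bis(benzyloxy)-6-hydroxyphenyl]hexanoate F3, in which the lactone oxygen has become the same marked phenol as in 9. F3 is taken through the operations of steps 7 to 9: Mitsunobu reaction with 14 to the diester methyl (3S)-3-[2,4-bis(benzyloxy)-6-{[(2S,3S)-4-methoxy-3-methyl-4-oxobutan-2-yl]oxy}phenyl]hexanoate F4; saponification to the diacid (3S)-3-[2,4-bis(benzyloxy)-6-{[(2S,3S)-3-carboxybutan-2-yl]oxy}phenyl]hexanoic acid F5; then (CF3CO)2O and MeOH, by way of the saturated bis(trifluoroacetyl) mixed anhydride F6 and the saturated chromanone mixed anhydride F7, to methyl (3S)-3-[(2S,3S)-5,7-bis(benzyloxy)-2,3-dimethyl-4-oxo-3,4-dihydro-2H-chromen-8-yl]hexanoate F8. Hydrogenolysis of F8 under the conditions of step 10 gives 20.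

**Step 7.** What may go wrong: steric retardation of the SN2 displacement (a mono-ortho-substituted phenol meets an alpha-branched secondary alkoxyphosphonium), so that E2 elimination toward the alpha,beta-unsaturated ester takes over.

Fallback (sets out from 9 and 13, returns at 19): the alcohol partner is changed to one without an acidifying carbonyl group. LiBH4 reduction of 13 gives (2R,3R)-2-methylbutane-1,3-diol F9. Silylation of the primary hydroxyl (TBSCl, imidazole) gives (2R,3R)-4-[(tert-butyldimethylsilyl)oxy]-3-methylbutan-2-ol F10. Mitsunobu reaction with 9 gives the ether methyl (3R,4E)-3-[2,4-bis(benzyloxy)-6-{[(2S,3R)-4-[(tert-butyldimethylsilyl)oxy]-3-methylbutan-2-yl]oxy}phenyl]hex-4-enoate F11. HF·pyridine frees the primary alcohol methyl (3R,4E)-3-[2,4-bis(benzyloxy)-6-{[(2S,3R)-4-hydroxy-3-methylbutan-2-yl]oxy}phenyl]hex-4-enoate F12. Oxidation (TEMPO, PhI(OAc)2, MeCN/H2O) gives the monoacid (2S,3S)-3-{3,5-bis(benzyloxy)-2-[(3R,4E)-1-methoxy-1-oxohex-4-en-3-yl]phenoxy}-2-methylbutanoic acid F13, which cyclises with (CF3CO)2O by way of its trifluoroacetic mixed anhydride F14 to 19. The side-chain methyl ester is never hydrolysed.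

**Step 3.** What may go wrong: ionisation of the allylic C–O(aryl) bond by zerovalent palladium (loss of the aryloxide or scrambling of C5') competing with oxidative addition to 5, and base-mediated conjugation of the beta,gamma-unsaturated ester.

Fallback (sets out from 2, returns at 6): the order of bond formation is reversed so that no allylic aryl ether meets zerovalent palladium. Alcohol 2 is hydroborated itself (excess HBpin, Cp2Zr(H)Cl cat.; the O–B bond is hydrolysed on work-up) to (2R,3E)-4-(4,4,5,5-tetramethyl-1,3,2-dioxaborolan-2-yl)but-3-en-2-ol F15, which is coupled with 5 under the conditions of step 3 to methyl (3E,5R)-5-hydroxyhex-3-enoate F16. Mitsunobu etherification of 1 with F16 (inversion at C5') then gives 6.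

**Step 11.** What may go wrong: O-alkylation at O7 instead of C-alkylation, double alkylation at C6 with dearomatisation, and base-induced epimerisation at C3.

Fallback (sets out from 20, returns at 22): the prenyl group is delivered from O7 by a second aromatic Claisen rearrangement under neutral conditions. The non-chelated 7-OH is etherified with 3-chloro-3-methylbut-1-yne (CuCl2·2H2O cat., DBU, MeCN, 0 °C) to methyl (3S)-3-{(2S,3S)-5-hydroxy-2,3-dimethyl-7-[(2-methylbut-3-yn-2-yl)oxy]-4-oxo-3,4-dihydro-2H-chromen-8-yl}hexanoate F17. Semihydrogenation (H2, Pd/CaCO3 poisoned with Pb(OAc)2, quinoline) gives methyl (3S)-3-{(2S,3S)-5-hydroxy-2,3-dimethyl-7-[(2-methylbut-3-en-2-yl)oxy]-4-oxo-3,4-dihydro-2H-chromen-8-yl}hexanoate F18. Heating (toluene, 110 °C) moves the group by a [3,3] shift to C6, the only free ortho position, and gives 22.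

## Further compounds

F1 | step 4 | (4S)-5,7-bis(benzyloxy)-4-propylchroman-2-ol (both configurations at C2) | CCC[C@H]1CC(O)Oc2cc(OCc3ccccc3)cc(OCc3ccccc3)c21
F2 | step 4 | (4S)-5,7-bis(benzyloxy)-4-propylchroman-2-one | CCC[C@H]1CC(=O)Oc2cc(OCc3ccccc3)cc(OCc3ccccc3)c21
F3 | step 4 | methyl (3S)-3-[2,4-bis(benzyloxy)-6-hydroxyphenyl]hexanoate | CCC[C@@H](CC(=O)OC)c1c(O)cc(OCc2ccccc2)cc1OCc1ccccc1
F4 | step 4 | methyl (3S)-3-[2,4-bis(benzyloxy)-6-{[(2S,3S)-4-methoxy-3-methyl-4-oxobutan-2-yl]oxy}phenyl]hexanoate | CCC[C@@H](CC(=O)OC)c1c(O[C@@H](C)[C@H](C)C(=O)OC)cc(OCc2ccccc2)cc1OCc1ccccc1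
F5 | step 4 | (3S)-3-[2,4-bis(benzyloxy)-6-{[(2S,3S)-3-carboxybutan-2-yl]oxy}phenyl]hexanoic acid | CCC[C@@H](CC(=O)O)c1c(O[C@@H](C)[C@H](C)C(=O)O)cc(OCc2ccccc2)cc1OCc1ccccc1
F6 | step 4 | bis(trifluoroacetic) mixed anhydride of F5 | CCC[C@@H](CC(=O)OC(=O)C(F)(F)F)c1c(O[C@@H](C)[C@H](C)C(=O)OC(=O)C(F)(F)F)cc(OCc2ccccc2)cc1OCc1ccccc1
F7 | step 4 | trifluoroacetic mixed anhydride of (3S)-3-[(2S,3S)-5,7-bis(benzyloxy)-2,3-dimethyl-4-oxo-3,4-dihydro-2H-chromen-8-yl]hexanoic acid | CCC[C@@H](CC(=O)OC(=O)C(F)(F)F)c1c(OCc2ccccc2)cc(OCc2ccccc2)c2c1O[C@@H](C)[C@H](C)C2=O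
F8 | step 4 | methyl (3S)-3-[(2S,3S)-5,7-bis(benzyloxy)-2,3-dimethyl-4-oxo-3,4-dihydro-2H-chromen-8-yl]hexanoate | CCC[C@@H](CC(=O)OC)c1c(OCc2ccccc2)cc(OCc2ccccc2)c2c1O[C@@H](C)[C@H](C)C2=O
F9 | step 7 | (2R,3R)-2-methylbutane-1,3-diol | OC[C@@H](C)[C@@H](C)O
F10 | step 7 | (2R,3R)-4-[(tert-butyldimethylsilyl)oxy]-3-methylbutan-2-ol | CC(C)(C)[Si](C)(C)OC[C@@H](C)[C@@H](C)O
F11 | step 7 | methyl (3R,4E)-3-[2,4-bis(benzyloxy)-6-{[(2S,3R)-4-[(tert-butyldimethylsilyl)oxy]-3-methylbutan-2-yl]oxy}phenyl]hex-4-enoate | COC(=O)C[C@H](/C=C/C)c1c(O[C@@H](C)[C@H](C)CO[Si](C)(C)C(C)(C)C)cc(OCc2ccccc2)cc1OCc1ccccc1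
F12 | step 7 | methyl (3R,4E)-3-[2,4-bis(benzyloxy)-6-{[(2S,3R)-4-hydroxy-3-methylbutan-2-yl]oxy}phenyl]hex-4-enoate | COC(=O)C[C@H](/C=C/C)c1c(O[C@@H](C)[C@H](C)CO)cc(OCc2ccccc2)cc1OCc1ccccc1
F13 | step 7 | (2S,3S)-3-{3,5-bis(benzyloxy)-2-[(3R,4E)-1-methoxy-1-oxohex-4-en-3-yl]phenoxy}-2-methylbutanoic acid | COC(=O)C[C@H](/C=C/C)c1c(O[C@@H](C)[C@H](C)C(=O)O)cc(OCc2ccccc2)cc1OCc1ccccc1
F14 | step 7 | trifluoroacetic mixed anhydride of F13 | COC(=O)C[C@H](/C=C/C)c1c(O[C@@H](C)[C@H](C)C(=O)OC(=O)C(F)(F)F)cc(OCc2ccccc2)cc1OCc1ccccc1
F15 | step 3 | (2R,3E)-4-(4,4,5,5-tetramethyl-1,3,2-dioxaborolan-2-yl)but-3-en-2-ol | C[C@@H](O)/C=C/B1OC(C)(C)C(C)(C)O1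
F16 | step 3 | methyl (3E,5R)-5-hydroxyhex-3-enoate | C[C@@H](O)/C=C/CC(=O)OC
F17 | step 11 | methyl (3S)-3-{(2S,3S)-5-hydroxy-2,3-dimethyl-7-[(2-methylbut-3-yn-2-yl)oxy]-4-oxo-3,4-dihydro-2H-chromen-8-yl}hexanoate | CCC[C@@H](CC(=O)OC)c1c(OC(C)(C)C#C)cc(O)c2c1O[C@@H](C)[C@H](C)C2=O
F18 | step 11 | methyl (3S)-3-{(2S,3S)-5-hydroxy-2,3-dimethyl-7-[(2-methylbut-3-en-2-yl)oxy]-4-oxo-3,4-dihydro-2H-chromen-8-yl}hexanoate | CCC[C@@H](CC(=O)OC)c1c(OC(C)(C)C=C)cc(O)c2c1O[C@@H](C)[C@H](C)C2=O
A1 | alternative 1 | 5,7-dihydroxy-4-propyl-2H-chromen-2-one | CCCc1cc(=O)oc2cc(O)cc(O)c12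
A2 | alternative 1 | pyranocoumarin: 4-propylcoumarin (lactone C1' to O7, C2'=C3' double bond) fused to the (2S,3S)-5-hydroxy-6-prenyl-2,3-dimethylchromanone of the target | CCCC1=CC(=O)Oc2c(CC=C(C)C)c(O)c3c(c21)O[C@@H](C)[C@H](C)C3=O
A3 | alternative 1 | (3'S)-dihydrocoumarin: lactone of the target acid between C1' and O7 | CCC[C@H]1CC(=O)Oc2c(CC=C(C)C)c(O)c3c(c21)O[C@@H](C)[C@H](C)C3=O
A4 | alternative 2 | 2-[(2S,3S)-5,7-bis(methoxymethoxy)-2,3-dimethyl-6-(3-methylbut-2-en-1-yl)-4-oxo-3,4-dihydro-2H-chromen-8-yl]-4,4,5,5-tetramethyl-1,3,2-dioxaborolane | COCOc1c(CC=C(C)C)c(OCOC)c2C(=O)[C@@H](C)[C@H](C)Oc2c1B1OC(C)(C)C(C)(C)O1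
A5 | alternative 3 | (2S,3S)-5,7-dihydroxy-2,3-dimethyl-6-(3-methylbut-2-en-1-yl)-2,3-dihydro-4H-chromen-4-one | CC(C)=CCc1c(O)cc2c(c1O)C(=O)[C@@H](C)[C@H](C)O2
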